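Numbers refer to the compound list after the steps. Atom labels: ring A = a1 (C–OMe), a2 (C–Me), a3 (C=O), a4 (spiro), a5 (C=O), a6 (CMe2); ring B = a4, Cc (CH–iPr), Cb, Ca, P2; pinane = P1–P7 (P1 and P5 bridgeheads, P6 the CMe2 bridge, P7 the CH2 bridge). Lower-case a1–a6 are atoms; capital A1–A9 are compounds of the rejected strategies.

## Analysis of the target

The target 28 is a dispiro compound. A pinane is joined through its quaternary carbon P2 to a cyclopentane (ring B), which shares the quaternary carbon a4 with ring A, a 3-methoxy-enone that is also a 1,3-diketone centred on a4. There are five stereocentres: the bridgeheads P1 and P5 (brought in by the terpene) and the contiguous P2, a4 and Cc. Read from the SMILES, a4 lies on the pinane face of the CMe2 bridge and Ca on the face of the CH2 bridge; on ring B the isopropyl group is cis to P3 and to the a3 carbonyl, and trans to P1 and to the a5 carbonyl. Sensitive features are the cyclobutane (a cation or radical at P2 opens or rearranges it), the non-enolisable diketone at a4 (retro-Claisen cleavage by nucleophiles) and the vinylogous ester (acid hydrolysis, and two oxygens that compete for the methyl group). The hard part is the pair of adjacent quaternary spiro carbons P2–a4 next to Cc, with P2 to be set against the bulk of the bridge. The handle is that P2 has a methylene neighbour, P3. In a pinene, P2=P3 is an alkene with one open face, so a carbon (Ca) tethered through a4–Cc–Cb can be delivered to both alkene carbons from that face and the extra Ca–P3 bond cut afterwards.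

## Retrosynthetic reasoning

**28 ⇒ 27.** The O–CH3 bond at a1 is cut last, because the enol ether is the most acid-labile group and the triketone 27 can enolise only through a2. The forward step has to methylate the a1 oxygen and not the a3 oxygen; the a3 oxygen sits between the spiro centre and the cis isopropyl group.

**27 ⇒ 26.** The a4–a5 bond is cut. This makes the quaternary centre a4 by an intramolecular acylation through a six-membered transition state. Cutting a2–a3 instead would require a4 to be quaternised first by an intermolecular acylation of a very hindered enolate with a pivaloyl-like electrophile. The forward step must deliver a5 to planar a4 on the face of ring B anti to the isopropyl group; the earlier configuration at a4 is erased.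

**26 ⇒ 21 + 24, and 24 ⇒ 22 + 23.** The a2–a3 bond is cut as an aldol addition followed by oxidation. A direct ester condensation of 19 with the enolate of 24 would be shorter, but the ester carbonyl of 19 is flanked by P2 and Cc and is too hindered; an aldehyde is not. Keto ester 24 has one enolisable position and comes from 22 and 23 by C-acylation.

**21 ⇒ 19 ⇒ 17 ⇒ 16.** Aldehyde 21 is ester 19 at a lower oxidation level, and the Cb methylene of 19 is the ketone of 17. In 17 the Ca–P3 bond is re-formed to give cyclopropyl ketone 16. The forward cleavage must break the cyclopropane bond external to ring B and not the fusion bond Ca–P2, whose cleavage would put a radical next to the cyclobutane.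

**16 ⇒ 15 (key disconnection).** Ca–P2 and Ca–P3 are cut together, which leads back to a carbenoid at Ca and the pinene alkene. This makes ring B and the quaternary P2 in one step, and the configuration at P2 is decided by the pinane itself.

**15 ⇒ 13.** The Ca–Cb bond is cut; Ca comes from a one-carbon diazo nucleophile acylated by the activated acid. The activation must avoid strong acid, which the pinene alkene does not tolerate.

**13 ⇒ 10.** The a4–Cc bond is cut as an ester-enolate [3,3] rearrangement, with P3–O re-formed and the alkene returned to the exocyclic position. The C–O stereocentre at P3 transfers its configuration to a4, and the ketene acetal geometry sets Cc. An intermolecular union of the two halves has no such relay.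

**10 ⇒ 8 + 9 ⇒ 7 ⇒ 5 ⇒ 3 + 4 ⇒ 1.** Direct allylic hydroxylation of 5 and acylation looks shorter but should fail. Both the ene step and the sigmatropic step of that hydroxylation occur on the open face, so the alkene geometry of 5 is retained, and the resulting hydroxy ester (ester syn to the carbinol) closes to a butenolide. The route therefore passes through ketone 7, where the ester is driven anti to the carbonyl. Reduction from the open face gives 8, and esterification of 8 with 9 under inversion gives 10 with the C–O bond on the open face. Enoate 5 comes from ketone 3 and phosphonate 4, and 3 from the terpene 1 by cleavage of the exocyclic alkene.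

## Alternatives that were turned down

**Alternative 1:** Ca–P2 and a4–Cc are cut in a radical [3+2] annulation between the alkylidene dioxanedione A2 (made from 3) and isopropenylcyclopropane A3, giving the dispiro Meldrum's acid A1.
- Forward key step: a thiyl radical opens A3 to a homoallyl radical. Its primary carbon adds to P2 of A2, and the resulting malonyl radical at a4 closes 5-exo with loss of the thiyl radical.
- For: ring B and both quaternary carbons form in one catalytic, convergent step, and P2 is set by the same facial bias. On step count to ring B this is stronger than the chosen route, which needs seven steps to reach 15.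
- Against: the radical must add intermolecularly to a fully substituted carbon next to the bridgehead, in competition with oligomerisation of A3. Cc is set only by remote induction in the 5-exo closure. In A1 the two acyl groups on a4 are equivalent, so a4 would have to be created later by telling two diastereotopic carbonyls apart while three carbons are inserted into a hindered spiro ring.
- Compared with it, the chosen route sets Cc by chirality transfer in a cyclic transition state and a4 by an intramolecular acylation steered by the neighbouring isopropyl group.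

**Alternative 2:** Ca–P2 and Cb–P3 are cut in a [2+2] cycloaddition of dichloroketene A6 with the 2-arylpinene A5, giving the fused dichlorocyclobutanone A4.
- Forward key step: the CCl2 carbon of A6 bonds to benzylic P2 and the carbonyl carbon to P3.
- For: an intermolecular, polarity-controlled reaction that tolerates trisubstituted alkenes. It sets P2 with the a4 carbon already attached and brings all six ring A carbons as one arene. On convergence at the first C–C bond it is stronger than the chosen route.
- Against: the doubly ortho-substituted aryl group shields the alkene, and its acetal protecting groups are exposed to the Lewis acidic by-products of ketene generation. In A4 the bond that must later be cut is Cb–P3, whereas strain-driven opening of such cyclobutanones breaks the acyl–CCl2 bond. Cc, its isopropyl group and ring B would then have to come from a dearomatising spirocyclisation with little control at a4 and Cc, followed by adjustment of the arene oxidation pattern.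
- Compared with it, the chosen route cleaves exactly the bond it needs to (Ca–P3) under stereoelectronic control and completes ring B, Cc included, before ring A is started.

**Alternative 3:** Cc–isopropyl and a4–a5 are cut in a conjugate addition–acylation on the spiro cyclopentene ester A8 with the keto acid chloride A9, giving the keto diester A7.
- Forward key step: a copper-mediated 1,4-addition of an isopropyl nucleophile to Cc, and trapping of the enolate at a4 by A9.
- For: Cc and a4 are set trans in one flask, all ring A carbons arrive together, and the final ring closure from the ethyl ketone side is driven by deprotonation of its product. That endgame is stronger and shorter than the dianion closure used here.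
- Against: A8 already contains the configured quaternary P2, so the hardest problem is moved into the preparation of A8, not solved. The face of addition at Cc is governed only by a spiro centre two atoms away. The fully substituted enolate at a4 has to attack a pivaloyl-like chloride, where O-acylation is likely.
- Compared with it, the chosen route sets P2 by the pinane face and Cc by chirality transfer, and makes the a4–a5 bond intramolecularly; its endgame is kept in reserve as a fallback.

Key step: step 8

## Route

Remark on the chemistry: 27 is a mobile keto–enol system and is written as the enol with the hydroxyl on a1; (+)-β-pinene is assumed to be of high enantiomeric purity, since no later step can raise it.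

Step 1
Reactants: 1 (+)-β-pinene
Product: 3 (−)-nopinone, via secondary ozonide 2 (not isolated)
Conditions: O3, CH2Cl2, −78 °C; Me2S, −78 → 25 °C
Reagents that add atoms: ozone, [O-][O+]=O
Why: Ozonolysis of the 1,1-disubstituted alkene (cycloaddition, cycloreversion and recombination to the ozonide, then reduction by the sulfide) is the standard route from β-pinene to nopinone. No stereocentre is touched and the cyclobutane is inert to ozone at −78 °C.

Step 2
Reactants: 3 (−)-nopinone; 4 trimethyl phosphonoacetate
Product: 5 methyl (2E)-2-[(1S,5R)-6,6-dimethylbicyclo[3.1.1]heptan-2-ylidene]acetate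
Conditions: NaH, THF, 0 → 65 °C
Reagents that add atoms: none
Why: Horner–Wadsworth–Emmons olefination; the small phosphonate anion adds to the ketone despite the neighbouring bridgehead, and the ester settles on the side of the P3 methylene. The E/Z ratio is of no consequence because step 3 ends with an equilibration of the alkene geometry.

Step 3
Reactants: 5 methyl (2E)-2-[(1S,5R)-6,6-dimethylbicyclo[3.1.1]heptan-2-ylidene]acetate
Product: 7 methyl (2E)-2-[(1S,5S)-6,6-dimethyl-3-oxobicyclo[3.1.1]heptan-2-ylidene]acetate, via (Z)-keto enoate 6 (not isolated)
Conditions: Rh2(cap)4 (dirhodium tetracaprolactamate, 1 mol %), t-BuOOH (70 % aq.), K2CO3, CH2Cl2, 25 °C; then I2 (5 mol %), CH2Cl2, daylight, 25 °C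
Reagents that add atoms: tert-butyl hydroperoxide, CC(C)(C)OO
Why: Radical allylic oxidation (Kharasch type): the tert-butylperoxy radical generated by the dirhodium catalyst abstracts hydrogen from P3, the only allylic methylene, and the mixed peroxide formed at the γ-carbon collapses to the ketone (Kornblum–DeLaMare). The first-formed cis-enedicarbonyl 6 holds ester and ketone side by side in one plane; iodine-catalysed isomerisation relieves this and should leave the ester anti to the ketone. This geometry later decides the configuration at a4.

Step 4
Reactants: 7 methyl (2E)-2-[(1S,5S)-6,6-dimethyl-3-oxobicyclo[3.1.1]heptan-2-ylidene]acetate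
Product: 8 methyl (2E)-2-[(1S,3S,5S)-3-hydroxy-6,6-dimethylbicyclo[3.1.1]heptan-2-ylidene]acetate
Conditions: NaBH4, CeCl3·7H2O, MeOH, −78 → −40 °C
Reagents that add atoms: none
Why: Luche reduction: the cerium-activated borohydride adds 1,2 to the ketone and spares the doubly activated alkene. Hydride comes from the face anti to the CMe2 bridge, whose inner methyl group lies over P3, so the hydroxyl ends up cis to the bridge (the course known for pinocarvone); with the ester anti to the carbinol carbon no lactone can form.

Step 5
Reactants: 8 methyl (2E)-2-[(1S,3S,5S)-3-hydroxy-6,6-dimethylbicyclo[3.1.1]heptan-2-ylidene]acetate; 9 3-methylbutanoic acid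
Product: 10 methyl (2E)-2-[(1S,3R,5S)-6,6-dimethyl-3-(3-methylbutanoyloxy)bicyclo[3.1.1]heptan-2-ylidene]acetate
Conditions: PPh3, i-PrO2CN=NCO2i-Pr, THF, 0 → 25 °C
Reagents that add atoms: none
Why: Mitsunobu esterification: the carboxylate displaces the oxyphosphonium group with SN2 inversion from the open face, which installs the isovalerate and turns the C–O bond to the face anti to the bridge in one operation. SN2′ attack is not expected because its terminus is the ester-bearing carbon.

Step 6
Reactants: 10 methyl (2E)-2-[(1S,3R,5S)-6,6-dimethyl-3-(3-methylbutanoyloxy)bicyclo[3.1.1]heptan-2-ylidene]acetate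
Product: 13 (2R,3R)-3-[(1S,5R)-6,6-dimethylbicyclo[3.1.1]hept-2-en-2-yl]-4-methoxy-4-oxo-2-(propan-2-yl)butanoic acid, via silyl ketene acetal 11 (not isolated), via trimethylsilyl ester 12 (not isolated)
Conditions: LiN(i-Pr)2, THF–DMPU (4:1), −78 °C; Me3SiCl, −78 → 40 °C; aq. citric acid
Reagents that add atoms: none
Why: Ireland–Claisen rearrangement: kinetic deprotonation in the presence of DMPU gives the ketene acetal with the isopropyl group cis to OSiMe3, and the [3,3] shift runs through a chair on the face of the C–O bond (anti to the bridge) with the acetal carbon turned away from the pinane. The a4–Cc bond forms suprafacially, so the carbinol centre and the E alkene set a4, the acetal geometry sets Cc (both R), and the alkene moves into the ring as P2=P3. Silylation at −78 °C keeps the lithium enolate from adding to the enoate.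

Step 7
Reactants: 13 (2R,3R)-3-[(1S,5R)-6,6-dimethylbicyclo[3.1.1]hept-2-en-2-yl]-4-methoxy-4-oxo-2-(propan-2-yl)butanoic acid
Product: 15 methyl (2R,3R)-5-diazo-2-[(1S,5R)-6,6-dimethylbicyclo[3.1.1]hept-2-en-2-yl]-4-oxo-3-(propan-2-yl)pentanoate, via acid chloride 14 (not isolated)
Conditions: NaH (1.0 equiv.), benzene, 0 °C; (COCl)2, pyridine (cat.), 0 → 25 °C; evaporate; CH2N2 (excess), Et2O, 0 °C
Reagents that add atoms: diazomethane, C=[N+]=[N-]
Why: The acid chloride is made from the sodium salt so that no hydrogen chloride meets the acid-labile pinene alkene and no amine base can epimerise Cc through a ketene. Acylation of diazomethane (first stage of the Arndt–Eistert sequence) then gives the diazoketone, the excess reagent taking up the hydrogen chloride.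

Step 8
Reactants: 15 methyl (2R,3R)-5-diazo-2-[(1S,5R)-6,6-dimethylbicyclo[3.1.1]hept-2-en-2-yl]-4-oxo-3-(propan-2-yl)pentanoate
Product: 16 cyclopropyl ketone with ring B fused to the cyclopropane Ca–P2–P3
Conditions: Cu(acac)2 (5 mol %), toluene, 110 °C, slow addition of 15 at high dilution
Reagents that add atoms: none
Why: Intramolecular cyclopropanation of an alkene by a metal carbenoid: Cu(acac)2, a divalent copper complex that the diazo compound reduces to the active monovalent copper, takes up the diazo carbon Ca with loss of N2, and the electrophilic carbenoid adds to the electron-rich P2=P3 bond in a concerted, asynchronous [2+1] step. The closest precedent is the copper- or rhodium-catalysed closure of 1-diazohex-5-en-2-ones to bicyclo[3.1.0]hexan-2-ones, of which 15 is a substituted member. Ring B closes through the bond Ca–P2 in a 5-exo sense, the three-atom tether a4–Cc–Cb being just long enough to bring Ca over the inner alkene carbon; the cyclopropane closes in the same event through Ca–P3 and is necessarily cis-fused. The three new stereocentres Ca, P2 and P3 are therefore locked to one another and only the alkene face is open to choice. That choice is made by the pinane: the inner methyl of the CMe2 bridge covers one face, so the tether swings to the other, which places Ca anti and a4 syn to the bridge. The centres a4 and Cc are not touched. The step needs cyclopropanation to win over C–H insertion, ylide formation at the ester carbonyl and carbene dimerisation; the five-membered transition state, the absence of any activated C–H bond within reach (only isopropyl methyl groups) and slow addition at high dilution should secure this.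

Step 9
Reactants: 16 cyclopropyl ketone with ring B fused to the cyclopropane Ca–P2–P3
Product: 17 methyl 6,6-dimethyl-4'-oxo-3'-(propan-2-yl)spiro[bicyclo[3.1.1]heptane-2,1'-cyclopentane]-2'-carboxylate
Conditions: SmI2 (2.5 equiv.), THF–MeOH, DMPU, −78 → 0 °C
Reagents that add atoms: none
Why: Single-electron reduction to the ketyl is followed by cyclopropylcarbinyl ring opening (the SmI2 cleavage of cyclopropyl ketones); the bond broken is Ca–P3, which stands nearly parallel to the ketyl π orbital, and not the fusion bond Ca–P2, which lies in the plane of ring B. The secondary radical at P3 (not a cyclobutylcarbinyl radical) is reduced and protonated and the samarium enolate is protonated at Ca, so Cc is never enolised and the methyl ester is untouched.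

Step 10
Reactants: 17 methyl 6,6-dimethyl-4'-oxo-3'-(propan-2-yl)spiro[bicyclo[3.1.1]heptane-2,1'-cyclopentane]-2'-carboxylate
Product: 18 1,3-dithiolane of 17 at Cb
Conditions: HSCH2CH2SH, BF3·OEt2, CH2Cl2, 0 → 25 °C
Reagents that add atoms: ethane-1,2-dithiol, SCCS
Why: Lewis acid catalysed dithioketalisation of a cyclopentanone that has one unhindered α-methylene. Should any enol form towards Cc, the trans arrangement of isopropyl and ester already present is the more stable one, so this centre is not at risk.

Step 11
Reactants: 18 1,3-dithiolane of 17 at Cb
Product: 19 methyl 6,6-dimethyl-3'-(propan-2-yl)spiro[bicyclo[3.1.1]heptane-2,1'-cyclopentane]-2'-carboxylate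
Conditions: Raney Ni (W-2), EtOH, 78 °C
Reagents that add atoms: none
Why: Raney Ni desulfurisation (Mozingo reduction) replaces both C–S bonds by C–H; ester and cyclobutane are inert, and Cc is now fixed.

Step 12
Reactants: 19 methyl 6,6-dimethyl-3'-(propan-2-yl)spiro[bicyclo[3.1.1]heptane-2,1'-cyclopentane]-2'-carboxylate
Product: 20 [6,6-dimethyl-3'-(propan-2-yl)spiro[bicyclo[3.1.1]heptane-2,1'-cyclopentan]-2'-yl]methanol
Conditions: LiAlH4, THF, 0 → 25 °C; aq. NaOH work-up
Reagents that add atoms: none
Why: LiAlH4 reduces even this hindered ester to the primary alcohol; no other reducible group is present.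

Step 13
Reactants: 20 [6,6-dimethyl-3'-(propan-2-yl)spiro[bicyclo[3.1.1]heptane-2,1'-cyclopentan]-2'-yl]methanol
Product: 21 6,6-dimethyl-3'-(propan-2-yl)spiro[bicyclo[3.1.1]heptane-2,1'-cyclopentane]-2'-carbaldehyde
Conditions: Dess–Martin periodinane, NaHCO3, CH2Cl2, 25 °C
Reagents that add atoms: none
Why: Dess–Martin oxidation stops at the aldehyde under buffered, non-epimerising conditions.

Step 14
Reactants: 22 methyl isobutyrate; 23 propanoyl chloride
Product: 24 methyl 2,2-dimethyl-3-oxopentanoate
Conditions: LiN(i-Pr)2, THF, −78 °C; enolate added to 23, −78 → 0 °C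
Reagents that add atoms: none
Why: C-acylation of a fully substituted lithium ester enolate by an acid chloride (crossed Claisen-type acylation); inverse addition keeps the product, which has a quaternary α-carbon and a single enolisable ethyl group, away from excess enolate.

Step 15
Reactants: 21 6,6-dimethyl-3'-(propan-2-yl)spiro[bicyclo[3.1.1]heptane-2,1'-cyclopentane]-2'-carbaldehyde; 24 methyl 2,2-dimethyl-3-oxopentanoate
Product: 25 aldol adduct (β-hydroxy ketone at a3)
Conditions: LiN(i-Pr)2, THF, −78 °C (24); then 21, −78 °C; AcOH quench
Reagents that add atoms: none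
Why: Directed aldol addition: the keto ester can be enolised only at the methylene of its ethyl group, and this lithium enolate adds to the hindered but reactive aldehyde at −78 °C. The two new stereocentres are removed in steps 16 and 17, so the diastereomer ratio does not matter.

Step 16
Reactants: 25 aldol adduct (β-hydroxy ketone at a3)
Product: 26 3,5-dioxo ester (1,3-diketone a1/a3 with the a5 ester)
Conditions: Dess–Martin periodinane, CH2Cl2, 25 °C
Reagents that add atoms: none
Why: Dess–Martin oxidation of a β-hydroxy ketone to the 1,3-diketone, a standard transformation that avoids retro-aldol cleavage.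

Step 17
Reactants: 26 3,5-dioxo ester (1,3-diketone a1/a3 with the a5 ester)
Product: 27 spiro triketone of ring A (enol form)
Conditions: LiN(i-Pr)2 (3 equiv.), THF, −78 → 0 °C; aq. HCl work-up
Reagents that add atoms: none
Why: Dieckmann-type Claisen cyclisation of a 3,5-dioxo ester through its dianion: the first equivalent of base removes the a2 proton, the second the only remaining α′ proton at a4, and this more reactive carbanion attacks the ester in a 6-exo-trig closure. The product remains protected as its a1–a2–a3 enolate, so methoxide does not reopen it. The electrophile should reach the planar a4 from the face of ring B anti to the neighbouring isopropyl group, which puts the a5 carbonyl trans and the a3 carbonyl cis to it, as in the target, whatever the earlier configuration at a4.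

Step 18
Reactants: 27 spiro triketone of ring A (enol form)
Product: 28 CNP0307059.1
Conditions: CH2N2, Et2O–MeOH, 0 °C
Reagents that add atoms: diazomethane, C=[N+]=[N-]
Why: Methylation of a vinylogous acid by diazomethane (proton transfer, then methyl transfer in the ion pair) occurs on oxygen only. Of the two enol oxygens the one on a1, next to the CMe2 group, is the more accessible, the one on a3 being buried between the spiro centre and the cis isopropyl group.

## Compound list

1 | (+)-β-pinene, (1R,5R)-6,6-dimethyl-2-methylidenebicyclo[3.1.1]heptane | C=C1CC[C@@H]2C[C@H]1C2(C)C | starting material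
2 | secondary ozonide of 1 (spiro-1,2,4-trioxolane at P2, both configurations at the spiro carbon) | C1OC2(CC[C@@H]3C[C@H]2C3(C)C)OO1 | intermediate
3 | (−)-nopinone, (1S,5R)-6,6-dimethylbicyclo[3.1.1]heptan-2-one | O=C1CC[C@@H]2C[C@H]1C2(C)C | intermediate
4 | trimethyl phosphonoacetate | COC(=O)CP(=O)(OC)OC | starting material
5 | methyl (2E)-2-[(1S,5R)-6,6-dimethylbicyclo[3.1.1]heptan-2-ylidene]acetate (ester on the side of P3) | COC(=O)/C=C1\CC[C@@H]2C[C@H]1C2(C)C | intermediate
6 | methyl (2Z)-2-[(1S,5S)-6,6-dimethyl-3-oxobicyclo[3.1.1]heptan-2-ylidene]acetate (ester syn to the ketone) | COC(=O)/C=C1\C(=O)C[C@@H]2C[C@H]1C2(C)C | intermediate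
7 | methyl (2E)-2-[(1S,5S)-6,6-dimethyl-3-oxobicyclo[3.1.1]heptan-2-ylidene]acetate (ester anti to the ketone) | COC(=O)/C=C1/C(=O)C[C@@H]2C[C@H]1C2(C)C | intermediate
8 | methyl (2E)-2-[(1S,3S,5S)-3-hydroxy-6,6-dimethylbicyclo[3.1.1]heptan-2-ylidene]acetate (OH cis to the CMe2 bridge) | COC(=O)/C=C1/[C@@H](O)C[C@@H]2C[C@H]1C2(C)C | intermediate
9 | 3-methylbutanoic acid | CC(C)CC(=O)O | starting material
10 | methyl (2E)-2-[(1S,3R,5S)-6,6-dimethyl-3-(3-methylbutanoyloxy)bicyclo[3.1.1]heptan-2-ylidene]acetate (acyloxy trans to the CMe2 bridge) | COC(=O)/C=C1/[C@H](OC(=O)CC(C)C)C[C@@H]2C[C@H]1C2(C)C | intermediate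
11 | trimethylsilyl ketene acetal of 10 (isopropyl cis to OSiMe3) | COC(=O)/C=C1/[C@H](O/C(O[Si](C)(C)C)=C/C(C)C)C[C@@H]2C[C@H]1C2(C)C | intermediate
12 | trimethylsilyl ester of 13 | [C@H](C(=O)OC)(C1=CC[C@@H]2C[C@H]1C2(C)C)[C@@H](C(C)C)C(=O)O[Si](C)(C)C | intermediate
13 | (2R,3R)-3-[(1S,5R)-6,6-dimethylbicyclo[3.1.1]hept-2-en-2-yl]-4-methoxy-4-oxo-2-(propan-2-yl)butanoic acid | [C@H](C(=O)OC)(C1=CC[C@@H]2C[C@H]1C2(C)C)[C@@H](C(C)C)C(=O)O | intermediate
14 | methyl (2R,3R)-4-chloro-2-[(1S,5R)-6,6-dimethylbicyclo[3.1.1]hept-2-en-2-yl]-4-oxo-3-(propan-2-yl)butanoate (acid chloride of 13) | [C@H](C(=O)OC)(C1=CC[C@@H]2C[C@H]1C2(C)C)[C@@H](C(C)C)C(=O)Cl | intermediate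
15 | methyl (2R,3R)-5-diazo-2-[(1S,5R)-6,6-dimethylbicyclo[3.1.1]hept-2-en-2-yl]-4-oxo-3-(propan-2-yl)pentanoate | [C@H](C(=O)OC)(C1=CC[C@@H]2C[C@H]1C2(C)C)[C@@H](C(C)C)C(=O)C=[N+]=[N-] | intermediate
16 | cyclopropyl ketone: ring B (a4–Cc–Cb(=O)–Ca–P2) cis-fused through Ca–P2 to the cyclopropane Ca–P2–P3 of the pinane; Ca anti and a4 syn to the CMe2 bridge; isopropyl cis to P3; CO2Me trans to isopropyl | [C@@H]2(C(=O)OC)[C@@H](C(C)C)C(=O)[C@@H]3[C@@]21[C@H]3C[C@@H]2C[C@H]1C2(C)C | intermediate
17 | methyl 6,6-dimethyl-4'-oxo-3'-(propan-2-yl)spiro[bicyclo[3.1.1]heptane-2,1'-cyclopentane]-2'-carboxylate (C2' syn to the CMe2 bridge; CO2Me trans to isopropyl; isopropyl on the side of P3) | [C@@H]2(C(=O)OC)[C@@H](C(C)C)C(=O)C[C@@]21CC[C@@H]2C[C@H]1C2(C)C | intermediate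
18 | 1,3-dithiolane of 17 at C4' (Cb) | [C@@H]2(C(=O)OC)[C@@H](C(C)C)C3(SCCS3)C[C@@]21CC[C@@H]2C[C@H]1C2(C)C | intermediate
19 | methyl 6,6-dimethyl-3'-(propan-2-yl)spiro[bicyclo[3.1.1]heptane-2,1'-cyclopentane]-2'-carboxylate (configuration as in 17) | [C@@H]2(C(=O)OC)[C@@H](C(C)C)CC[C@@]21CC[C@@H]2C[C@H]1C2(C)C | intermediate
20 | [6,6-dimethyl-3'-(propan-2-yl)spiro[bicyclo[3.1.1]heptane-2,1'-cyclopentan]-2'-yl]methanol | [C@@H]2(CO)[C@@H](C(C)C)CC[C@@]21CC[C@@H]2C[C@H]1C2(C)C | intermediate
21 | 6,6-dimethyl-3'-(propan-2-yl)spiro[bicyclo[3.1.1]heptane-2,1'-cyclopentane]-2'-carbaldehyde | [C@@H]2(C=O)[C@@H](C(C)C)CC[C@@]21CC[C@@H]2C[C@H]1C2(C)C | intermediate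
22 | methyl isobutyrate (methyl 2-methylpropanoate) | COC(=O)C(C)C | starting material
23 | propanoyl chloride | CCC(Cl)=O | starting material
24 | methyl 2,2-dimethyl-3-oxopentanoate | CCC(=O)C(C)(C)C(=O)OC | intermediate
25 | methyl 5-hydroxy-2,2,4-trimethyl-3-oxo-5-(spirocyclopentyl)pentanoate, the spirocyclopentyl group being that of 21 (mixture at the carbinol and methyl-bearing carbons) | [C@@H]2(C(O)C(C)C(=O)C(C)(C)C(=O)OC)[C@@H](C(C)C)CC[C@@]21CC[C@@H]2C[C@H]1C2(C)C | intermediate
26 | methyl 2,2,4-trimethyl-3,5-dioxo-5-(spirocyclopentyl)pentanoate (keto–enol mixture; methyl-bearing carbon epimerisable) | [C@@H]2(C(=O)C(C)C(=O)C(C)(C)C(=O)OC)[C@@H](C(C)C)CC[C@@]21CC[C@@H]2C[C@H]1C2(C)C | intermediate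
27 | 4''-hydroxy-3'',5'',5'',6,6-pentamethyl-3'-(propan-2-yl)dispiro[bicyclo[3.1.1]heptane-2,1'-cyclopentane-2',1''-cyclohexan]-3''-ene-2'',6''-dione (enol of the triketone; a5 carbonyl trans to isopropyl) | OC1=C(C)C(=O)[C@@]2(C(=O)C1(C)C)[C@@H](C(C)C)CC[C@@]21CC[C@@H]2C[C@H]1C2(C)C | intermediate
28 | CNP0307059.1, 4''-methoxy-3'',5'',5'',6,6-pentamethyl-3'-(propan-2-yl)dispiro[bicyclo[3.1.1]heptane-2,1'-cyclopentane-2',1''-cyclohexan]-3''-ene-2'',6''-dione (a4 syn to the CMe2 bridge; isopropyl cis to P3 and to the a3 carbonyl) | COC1=C(C)C(=O)[C@@]2(C(=O)C1(C)C)[C@@H](C(C)C)CC[C@@]21CC[C@@H]2C[C@H]1C2(C)C | target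

## Step count and least certain steps

Total: 18 steps. Longest linear sequence: 17 steps (steps 1–13 and 15–18, from 1); step 14 is a one-step side branch.

**Step 8 (key step).** The carbenoid may be diverted before it reaches the alkene, by insertion into a C–H bond, by attack of the ester carbonyl oxygen, or by dimerisation, because the inner alkene carbon P2 is fully substituted and shielded by the bridgehead. Leakage to the hindered face is the lesser risk. Fallback, from 14 back to 17, with a stabilised acceptor–acceptor carbenoid: acid chloride 14 is added to the lithium enolate of tert-butyl acetate to give tert-butyl β-keto ester F1. Diazo transfer with 4-acetamidobenzenesulfonyl azide and Et3N gives diazo β-keto ester F2. Rh2(OAc)4 (divalent rhodium) in CH2Cl2 should close cyclopropane β-keto ester F3 on the same alkene face. SmI2 opens the external cyclopropane bond to ring-opened β-keto ester F4, and CF3CO2H followed by warming removes the tert-butyl ester with decarboxylation to give 17.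

**Step 3.** The allylic position of an electron-poor alkene may be oxidised slowly, the very electrophilic product may be attacked by the peroxide anion, and the geometric equilibration may stay incomplete. Fallback, from 1 to 10, which places the oxygen on P3 before the ester is introduced: allylic hydroxylation of 1 with SeO2 (catalytic) and t-BuOOH gives (−)-trans-pinocarveol F5. Acylation with 3-methylbutanoyl chloride and pyridine gives pinocarvyl isovalerate F6. Ozonolysis gives acyloxy ketone F7. A Wittig reaction with methyl (triphenylphosphoranylidene)acetate in hot toluene gives 10 after chromatographic removal of (Z)-acyloxy enoate F8. This also bypasses steps 4 and 5.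

**Step 6.** Control of the ketene acetal geometry may be incomplete, or part of the material may react through a boat, which erodes the configuration at Cc; deprotonation at the γ-position of the enoate is a second possible leak. Fallback, from 13 to 17, replacing kinetic by thermodynamic control: acid 13 is taken on together with Cc-epimeric acid F9 through steps 7–9. The mixture of 17 and Cc-epimeric ketone F10 is then equilibrated with DBU in toluene; with the ester fixed on a4, the trans arrangement, which is 17, is the more stable one.

**Step 17.** The tertiary a4–H may be removed too slowly, so that the enolate oxygen on a3 closes onto the ester to give an enol lactone, or the facial selectivity at a4 may be insufficient. Fallback, from 19 to 27, with the order of the two acylations reversed: keto ester 24 is saponified with LiOH to 2,2-dimethyl-3-oxopentanoic acid F12 and converted with (COCl)2 into 2,2-dimethyl-3-oxopentanoyl chloride F11. The lithium enolate of 19 is C-acylated with F11, anti to the isopropyl group, to give keto diester F13 (the same compound as A7). KOt-Bu in THF then closes ring A from the ethyl ketone enolate onto the ring ester, a Dieckmann closure driven by deprotonation of 27.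

**Step 18.** Methylation may occur in part on the a3 oxygen. Fallback, from 27 to 28, replacing irreversible O-alkylation by reversible acid-catalysed enol ether formation: HC(OMe)3 and TsOH in MeOH add methanol to the more accessible a1 carbonyl and equilibrate the enol ethers through the ketal; no new compound is involved (F0).

## Further compounds

F1 | step 8 | tert-butyl β-keto ester from 14 (methyl ester, pinenyl and isopropyl groups as in 15) | [C@H](C(=O)OC)(C1=CC[C@@H]2C[C@H]1C2(C)C)[C@@H](C(C)C)C(=O)CC(=O)OC(C)(C)C
F2 | step 8 | α-diazo-β-keto ester of F1 | [C@H](C(=O)OC)(C1=CC[C@@H]2C[C@H]1C2(C)C)[C@@H](C(C)C)C(=O)C(=[N+]=[N-])C(=O)OC(C)(C)C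
F3 | step 8 | cyclopropane β-keto ester (16 with CO2t-Bu on Ca) | [C@@H]2(C(=O)OC)[C@@H](C(C)C)C(=O)[C@]3(C(=O)OC(C)(C)C)[C@@]21[C@H]3C[C@@H]2C[C@H]1C2(C)C
F4 | step 8 | ring-opened β-keto ester (17 with CO2t-Bu on Ca, epimerisable there) | [C@@H]2(C(=O)OC)[C@@H](C(C)C)C(=O)C(C(=O)OC(C)(C)C)[C@@]21CC[C@@H]2C[C@H]1C2(C)C
F5 | step 3 | (−)-trans-pinocarveol, (1S,3R,5S)-6,6-dimethyl-2-methylidenebicyclo[3.1.1]heptan-3-ol | C=C1[C@H](O)C[C@@H]2C[C@H]1C2(C)C
F6 | step 3 | (1S,3R,5S)-6,6-dimethyl-2-methylidenebicyclo[3.1.1]heptan-3-yl 3-methylbutanoate | C=C1[C@H](OC(=O)CC(C)C)C[C@@H]2C[C@H]1C2(C)C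
F7 | step 3 | (1S,3R,5S)-6,6-dimethyl-2-oxobicyclo[3.1.1]heptan-3-yl 3-methylbutanoate | O=C1[C@H](OC(=O)CC(C)C)C[C@@H]2C[C@H]1C2(C)C
F8 | step 3 | methyl (2Z)-2-[(1S,3R,5S)-6,6-dimethyl-3-(3-methylbutanoyloxy)bicyclo[3.1.1]heptan-2-ylidene]acetate (geometric isomer of 10) | COC(=O)/C=C1\[C@H](OC(=O)CC(C)C)C[C@@H]2C[C@H]1C2(C)C
F9 | step 6 | Cc-epimer of acid 13 | [C@H](C(=O)OC)(C1=CC[C@@H]2C[C@H]1C2(C)C)[C@H](C(C)C)C(=O)O
F10 | step 6 | Cc-epimer of ketone 17 | [C@@H]2(C(=O)OC)[C@H](C(C)C)C(=O)C[C@@]21CC[C@@H]2C[C@H]1C2(C)C
F11 | step 17 | 2,2-dimethyl-3-oxopentanoyl chloride | CCC(=O)C(C)(C)C(Cl)=O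
F12 | step 17 | 2,2-dimethyl-3-oxopentanoic acid | CCC(=O)C(C)(C)C(=O)O
F13 | step 17 | keto diester, quaternary at a4 (ester and 2,2-dimethyl-3-oxopentanoyl group on a4) | COC(=O)[C@@]2(C(=O)C(C)(C)C(=O)CC)[C@@H](C(C)C)CC[C@@]21CC[C@@H]2C[C@H]1C2(C)C
F0 | step 18 | none | none
A1 | alternative 1 | dispiro Meldrum's acid with isopropenyl on Cc | CC1(C)OC(=O)C2(C(=O)O1)[C@@H](C(C)=C)CC[C@@]21CC[C@@H]2C[C@H]1C2(C)C
A2 | alternative 1 | alkylidene Meldrum's acid of 3 | CC1(C)OC(=O)C(C(=O)O1)=C1CC[C@@H]2C[C@H]1C2(C)C
A3 | alternative 1 | isopropenylcyclopropane | CC(=C)C1CC1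
A4 | alternative 2 | fused dichlorocyclobutanone | O=C3C(Cl)(Cl)[C@]1(c2c(OCOC)c(C)c(OC)c(C)c2OCOC)[C@H]3C[C@@H]2C[C@H]1C2(C)C
A5 | alternative 2 | 2-arylpinene (aryl = 4-methoxy-2,6-bis(methoxymethoxy)-3,5-dimethylphenyl) | COCOc1c(C)c(OC)c(C)c(OCOC)c1C1=CC[C@@H]2C[C@H]1C2(C)C
A6 | alternative 2 | dichloroketene | ClC(Cl)=C=O
A7 | alternative 3 | quaternary keto diester with isopropyl on Cc | COC(=O)[C@@]2(C(=O)C(C)(C)C(=O)CC)[C@@H](C(C)C)CC[C@@]21CC[C@@H]2C[C@H]1C2(C)C
A8 | alternative 3 | spiro cyclopentene ester | COC(=O)C1=CCC[C@@]12CC[C@@H]3C[C@H]2C3(C)C
A9 | alternative 3 | 2,2-dimethyl-3-oxopentanoyl chloride | CCC(=O)C(C)(C)C(Cl)=O
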